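**Retrosynthetic overview**

1. The side chain is numbered C1' (ring-bound CH2) to C32'; the target is the (7'S,11'R,27'S) isomer with all four C=C bonds E. No ring is formed in the route: ring A (quinone ring) and ring B (benzo ring) are bought together as 1,4-dimethoxy-2-methylnaphthalene, and ring A is oxidised to the quinone in the last step.
2. Key disconnection C21'–C22': in the 1,5-diene C18'=C19'(CH3)–C20'H2–C21'H2–C22'H=C23'(CH3), C20'–C21' can be carried as the terminal vinyl group of a conjugated diene (the only monosubstituted C=C of tetraene 27) and C22' as the iodine-bearing carbon of (E)-alkenyl iodide 6. A one-pot hydroboration/B-alkyl Suzuki–Miyaura coupling joins the two.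
3. Tetraene 27 is assembled by two copper-catalysed Grignard couplings (C9'–C10' and C12'–C13') and one alkyne methylalumination/nickel-catalysed benzylic coupling (C1'–C2'); the trienyl acetate 12 comes from geranyl acetate.
4. The stereocentres are bought: C7' from (R)-citronellyl bromide, C11' from (S)-3-bromo-2-methylpropan-1-ol, C27' from (S)-citronellyl bromide. E geometry comes from syn-methylalumination (C2'=C3', C22'=C23'), from geranyl acetate (C14'=C15') and from SeO2 oxidation (C18'=C19').

Key step: step 18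

Remark: compounds 1, 7, 9, 13 and 15 are taken as catalogue chemicals; CIP analysis of the given SMILES gives 7'S, 11'R, 27'S, and the route is built for these.

**Route**

Step 1
Reactants: 1 (S)-citronellyl bromide [(6S)-8-bromo-2,6-dimethyloct-2-ene]
Product: 2 (3S)-1-bromo-3,7-dimethyloctane
Conditions: H2 (1 atm), PtO2 (cat.), EtOAc, rt
Reagents that add atoms: none
Why: Heterogeneous hydrogenation of the isolated trisubstituted alkene in a neutral solvent should leave the primary C–Br bond and the remote stereocentre untouched.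

Step 2
Reactants: 2 (3S)-1-bromo-3,7-dimethyloctane
Product: 3 [(6S)-6,10-dimethylundec-1-yn-1-yl]trimethylsilane
Conditions: 1-(trimethylsilyl)propyne, n-BuLi, TMEDA, THF, −20 °C; then 2, DMPU, −78 °C → rt
Reagents that add atoms: 1-(trimethylsilyl)propyne, C[Si](C)(C)C#CC
Why: SN2 alkylation of the propargylic carbanion of the silyl-capped propyne by a primary bromide should give the propargyl product, the silyl group blocking the alkyne terminus, with the stereocentre three atoms away from the reacting carbon.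

Step 3
Reactants: 3 [(6S)-6,10-dimethylundec-1-yn-1-yl]trimethylsilane
Product: 4 (5S)-5,9-dimethyldec-1-yne
Conditions: K2CO3 (cat.), MeOH, rt
Reagents that add atoms: none
Why: Base-catalysed methanolysis of the C(sp)–Si bond (protodesilylation) should free the terminal alkyne without touching anything else.

Step 4
Reactants: 4 (5S)-5,9-dimethyldec-1-yne
Product: 6 (1E,6S)-1-iodo-2,6,10-trimethylundec-1-ene, via alkenylalane 5 (not isolated)
Conditions: AlMe3 (2 equiv), Cp2ZrCl2 (0.25 equiv), CH2Cl2, 0 °C → rt; then I2, THF, −30 °C → 0 °C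
Reagents that add atoms: trimethylaluminium, C[Al](C)C; iodine, II
Why: Negishi zirconium-catalysed methylalumination adds methyl and aluminium syn across the terminal alkyne (methyl on the internal carbon), and iodinolysis of the C–Al bond with retention should give the E iodide.

Step 5
Reactants: 7 1,4-dimethoxy-2-methylnaphthalene
Product: 8 2-(chloromethyl)-1,4-dimethoxy-3-methylnaphthalene
Conditions: (CH2O)n, conc. aq. HCl, AcOH, 40 °C
Reagents that add atoms: formaldehyde (as paraformaldehyde), C=O; hydrogen chloride, Cl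
Why: Blanc chloromethylation should occur at C3, the only free position of the electron-rich ring that carries both methoxy groups.

Step 6
Reactants: 9 geranyl acetate [(2E)-3,7-dimethylocta-2,6-dien-1-yl acetate]
Product: 10 (2E,6E)-8-hydroxy-3,7-dimethylocta-2,6-dien-1-yl acetate
Conditions: SeO2 (0.1 equiv), t-BuOOH (70% aq.), salicylic acid (cat.), CH2Cl2, rt
Reagents that add atoms: tert-butyl hydroperoxide, CC(C)(C)OO; selenium dioxide (oxygen carrier, reoxidised), O=[Se]=O
Why: Catalytic SeO2 allylic oxidation (ene reaction, then [2,3]-sigmatropic shift; Riley-type oxidation) should oxidise the E-methyl of the distal, more electron-rich alkene to the (E)-allylic alcohol, the C2=C3 alkene being deactivated by the allylic acetate.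

Step 7
Reactants: 10 (2E,6E)-8-hydroxy-3,7-dimethylocta-2,6-dien-1-yl acetate
Product: 11 (2E,6E)-3,7-dimethyl-8-oxoocta-2,6-dien-1-yl acetate
Conditions: MnO2 (activated, excess), CH2Cl2, rt
Reagents that add atoms: none
Why: MnO2 oxidises allylic alcohols chemoselectively to enals and should not affect the acetate or the alkene geometry.

Step 8
Reactants: 11 (2E,6E)-3,7-dimethyl-8-oxoocta-2,6-dien-1-yl acetate
Product: 12 (2E,6E)-3,7-dimethylnona-2,6,8-trien-1-yl acetate
Conditions: Ph3PCH3Br, n-BuLi, THF, 0 °C; then 11, −78 °C → 0 °C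
Reagents that add atoms: methyltriphenylphosphonium bromide, C[P+](c1ccccc1)(c1ccccc1)c1ccccc1.[Br-]
Why: Wittig methylenation of the enal by the non-stabilised ylide at low temperature should be much faster than attack on the acetate and creates no new stereo-element.

Step 9
Reactants: 13 (2S)-3-bromo-2-methylpropan-1-ol
Product: 14 [(2S)-3-bromo-2-methylpropoxy](tert-butyl)dimethylsilane
Conditions: TBSCl, imidazole, CH2Cl2, 0 °C → rt
Reagents that add atoms: tert-butyldimethylsilyl chloride, CC(C)(C)[Si](C)(C)Cl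
Why: Imidazole-promoted silylation of the primary alcohol protects the oxygen for the organometallic steps that follow.

Step 10
Reactants: 15 (R)-citronellyl bromide [(6R)-8-bromo-2,6-dimethyloct-2-ene]; 14 [(2S)-3-bromo-2-methylpropoxy](tert-butyl)dimethylsilane
Product: 17 tert-butyldimethyl{[(2R,6S)-2,6,10-trimethylundec-9-en-1-yl]oxy}silane, via Grignard reagent 16 (not isolated)
Conditions: 15, Mg, THF, 40 °C; then 14, Li2CuCl4 (3 mol %), THF, −10 °C → rt
Reagents that add atoms: none
Why: Copper-catalysed sp3–sp3 coupling of a primary Grignard reagent with a primary bromide (Kochi–Schlosser coupling) forms C9'–C10' and does not touch either stereocentre, since neither is a reacting carbon.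

Step 11
Reactants: 17 tert-butyldimethyl{[(2R,6S)-2,6,10-trimethylundec-9-en-1-yl]oxy}silane
Product: 19 (4S,8R)-9-[(tert-butyldimethylsilyl)oxy]-4,8-dimethylnonan-1-ol, via aldehyde 18 (not isolated)
Conditions: O3, CH2Cl2/MeOH, −78 °C; then NaBH4, −78 °C → rt
Reagents that add atoms: ozone, [O-][O+]=O
Why: Ozonolysis of the only C=C bond with reductive work-up should give the primary alcohol; the aldehyde stage has no α-stereocentre to epimerise.

Step 12
Reactants: 19 (4S,8R)-9-[(tert-butyldimethylsilyl)oxy]-4,8-dimethylnonan-1-ol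
Product: 20 tert-butyl{[(2R,6S)-9-iodo-2,6-dimethylnonyl]oxy}dimethylsilane
Conditions: I2, PPh3, imidazole, CH2Cl2, 0 °C → rt
Reagents that add atoms: iodine, II
Why: Appel-type iodination of a primary alcohol under imidazole buffering should leave the silyl ether intact.

Step 13
Reactants: 20 tert-butyl{[(2R,6S)-9-iodo-2,6-dimethylnonyl]oxy}dimethylsilane
Product: 21 tert-butyl{[(2R,6S)-2,6-dimethylundec-10-yn-1-yl]oxy}dimethylsilane
Conditions: LiC≡CH·H2NCH2CH2NH2, DMSO, 10 °C → rt
Reagents that add atoms: lithium acetylide (ethylenediamine complex), [Li]C#C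
Why: SN2 alkylation of lithium acetylide by an unhindered primary iodide in DMSO should install the C2'≡C3' terminal alkyne.

Step 14
Reactants: 21 tert-butyl{[(2R,6S)-2,6-dimethylundec-10-yn-1-yl]oxy}dimethylsilane; 8 2-(chloromethyl)-1,4-dimethoxy-3-methylnaphthalene
Product: 23 tert-butyl{[(2R,6S,10E)-12-(1,4-dimethoxy-3-methylnaphthalen-2-yl)-2,6,10-trimethyldodec-10-en-1-yl]oxy}dimethylsilane, via alkenylalane 22 (not isolated)
Conditions: AlMe3 (2 equiv), Cp2ZrCl2 (0.25 equiv), CH2Cl2, rt; then 8, NiCl2(PPh3)2 (3 mol %)/n-BuLi (6 mol %, gives zerovalent nickel), THF, rt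
Reagents that add atoms: trimethylaluminium, C[Al](C)C
Why: Negishi methylalumination sets the C2'=C3' E geometry by syn addition, and the alkenylalane should couple with the benzylic chloride under zerovalent nickel catalysis (Negishi-type alkenyl–benzyl cross-coupling) with retention, the silyl ether being inert to AlMe3.

Step 15
Reactants: 23 tert-butyl{[(2R,6S,10E)-12-(1,4-dimethoxy-3-methylnaphthalen-2-yl)-2,6,10-trimethyldodec-10-en-1-yl]oxy}dimethylsilane
Product: 24 (2R,6S,10E)-12-(1,4-dimethoxy-3-methylnaphthalen-2-yl)-2,6,10-trimethyldodec-10-en-1-ol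
Conditions: TBAF, THF, rt
Reagents that add atoms: none
Why: Fluoride cleavage of the Si–O bond should release the primary alcohol without affecting the aryl ethers or the alkene.

Step 16
Reactants: 24 (2R,6S,10E)-12-(1,4-dimethoxy-3-methylnaphthalen-2-yl)-2,6,10-trimethyldodec-10-en-1-ol
Product: 25 2-[(2E,7S,11R)-12-bromo-3,7,11-trimethyldodec-2-en-1-yl]-1,4-dimethoxy-3-methylnaphthalene
Conditions: CBr4, PPh3, CH2Cl2, 0 °C
Reagents that add atoms: carbon tetrabromide, BrC(Br)(Br)Br
Why: The Appel reaction converts the primary alcohol into the bromide under neutral conditions, and the adjacent C11' stereocentre is not a reacting carbon.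

Step 17
Reactants: 25 2-[(2E,7S,11R)-12-bromo-3,7,11-trimethyldodec-2-en-1-yl]-1,4-dimethoxy-3-methylnaphthalene; 12 (2E,6E)-3,7-dimethylnona-2,6,8-trien-1-yl acetate
Product: 27 2-[(2E,7S,11R,14E,18E)-3,7,11,15,19-pentamethylhenicosa-2,14,18,20-tetraen-1-yl]-1,4-dimethoxy-3-methylnaphthalene, via Grignard reagent 26 (not isolated)
Conditions: 25, Mg, THF, 45 °C; then fast addition to 12, Li2CuCl4 (5 mol %), THF, −30 °C → 0 °C
Reagents that add atoms: none
Why: Copper-catalysed allylic substitution of a primary allylic acetate by a primary Grignard reagent should go at the α-carbon (SN2) with retention of the E geometry, because γ-attack would build a quaternary carbon, and the remote diene is not involved.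

Step 18
Reactants: 27 2-[(2E,7S,11R,14E,18E)-3,7,11,15,19-pentamethylhenicosa-2,14,18,20-tetraen-1-yl]-1,4-dimethoxy-3-methylnaphthalene; 6 (1E,6S)-1-iodo-2,6,10-trimethylundec-1-ene
Product: 29 2-[(2E,7S,11R,14E,18E,22E,27S)-3,7,11,15,19,23,27,31-octamethyldotriaconta-2,14,18,22-tetraen-1-yl]-1,4-dimethoxy-3-methylnaphthalene, via alkylborane 28 (not isolated)
Conditions: 9-BBN (1.2 equiv), THF, 0 °C → rt; then 6, Pd(dppf)Cl2 (5 mol %), AsPh3 (5 mol %), Cs2CO3, DMF/H2O, rt
Reagents that add atoms: none
Why: 9-BBN adds syn and anti-Markovnikov to C20'=C21', the only monosubstituted C=C of 27, placing boron on C21'; after base activation the primary alkyl group is transferred from boron to the alkenylpalladium iodide formed by oxidative addition of 6 to zerovalent palladium, and reductive elimination forges C21'–C22'. The closest known reaction type is the B-alkyl Suzuki–Miyaura coupling of 9-BBN adducts of terminal alkenes with (E)-1-iodo-2-methylalkenes. No ring is closed and no stereocentre is created; the C22'=C23' geometry is carried over from 6 with retention and the C18'=C19' geometry is untouched because the borane is homoallylic, never allylic. The step needs site selectivity (vinyl over four trisubstituted alkenes), regioselectivity (boron at C21', not C20') and suppression of β-hydride elimination; the first two are secured by the bulk of 9-BBN and by the fully substituted C19' next to C20', the third by the wide-bite-angle dppf ligand with AsPh3. In one operation the extra unsaturation at C20'/C21' is removed, the two large fragments are united and the whole carbon skeleton is completed.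

Step 19
Reactants: 29 2-[(2E,7S,11R,14E,18E,22E,27S)-3,7,11,15,19,23,27,31-octamethyldotriaconta-2,14,18,22-tetraen-1-yl]-1,4-dimethoxy-3-methylnaphthalene
Product: 30 2-methyl-3-[(2E,7S,11R,14E,18E,22E,27S)-3,7,11,15,19,23,27,31-octamethyldotriaconta-2,14,18,22-tetraen-1-yl]naphthalene-1,4-dione (target)
Conditions: (NH4)2Ce(NO3)6, MeCN/H2O/CH2Cl2, 0 °C
Reagents that add atoms: water, O
Why: Oxidative demethylation of the 1,4-dimethoxyarene by (NH4)2Ce(NO3)6 (water attacks the arene radical cation and methanol is lost) should give the quinone at 0 °C without touching the isolated trisubstituted alkenes or the stereocentres.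

**Compound list**

1 | (S)-citronellyl bromide, (6S)-8-bromo-2,6-dimethyloct-2-ene | BrCC[C@@H](C)CCC=C(C)C | starting material
2 | (3S)-1-bromo-3,7-dimethyloctane | BrCC[C@@H](C)CCCC(C)C | intermediate
3 | [(6S)-6,10-dimethylundec-1-yn-1-yl]trimethylsilane | C[Si](C)(C)C#CCCC[C@@H](C)CCCC(C)C | intermediate
4 | (5S)-5,9-dimethyldec-1-yne | C#CCCC[C@@H](C)CCCC(C)C | intermediate
5 | dimethyl[(1E,6S)-2,6,10-trimethylundec-1-en-1-yl]alumane (not isolated) | C[Al](C)/C=C(\C)CCC[C@@H](C)CCCC(C)C | intermediate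
6 | (1E,6S)-1-iodo-2,6,10-trimethylundec-1-ene | I/C=C(\C)CCC[C@@H](C)CCCC(C)C | intermediate
7 | 1,4-dimethoxy-2-methylnaphthalene | COc1c(C)cc(OC)c2ccccc12 | starting material
8 | 2-(chloromethyl)-1,4-dimethoxy-3-methylnaphthalene | COc1c(C)c(CCl)c(OC)c2ccccc12 | intermediate
9 | geranyl acetate, (2E)-3,7-dimethylocta-2,6-dien-1-yl acetate | CC(=O)OC/C=C(\C)CCC=C(C)C | starting material
10 | (2E,6E)-8-hydroxy-3,7-dimethylocta-2,6-dien-1-yl acetate | CC(=O)OC/C=C(\C)CC/C=C(\C)CO | intermediate
11 | (2E,6E)-3,7-dimethyl-8-oxoocta-2,6-dien-1-yl acetate | CC(=O)OC/C=C(\C)CC/C=C(\C)C=O | intermediate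
12 | (2E,6E)-3,7-dimethylnona-2,6,8-trien-1-yl acetate | CC(=O)OC/C=C(\C)CC/C=C(\C)C=C | intermediate
13 | (2S)-3-bromo-2-methylpropan-1-ol | OC[C@H](C)CBr | starting material
14 | [(2S)-3-bromo-2-methylpropoxy](tert-butyl)dimethylsilane | BrC[C@@H](C)CO[Si](C)(C)C(C)(C)C | intermediate
15 | (R)-citronellyl bromide, (6R)-8-bromo-2,6-dimethyloct-2-ene | BrCC[C@H](C)CCC=C(C)C | starting material
16 | [(3R)-3,7-dimethyloct-6-en-1-yl]magnesium bromide (not isolated) | Br[Mg]CC[C@H](C)CCC=C(C)C | intermediate
17 | tert-butyldimethyl{[(2R,6S)-2,6,10-trimethylundec-9-en-1-yl]oxy}silane | CC(C)=CCC[C@@H](C)CCC[C@@H](C)CO[Si](C)(C)C(C)(C)C | intermediate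
18 | (4S,8R)-9-[(tert-butyldimethylsilyl)oxy]-4,8-dimethylnonanal (not isolated) | O=CCC[C@@H](C)CCC[C@@H](C)CO[Si](C)(C)C(C)(C)C | intermediate
19 | (4S,8R)-9-[(tert-butyldimethylsilyl)oxy]-4,8-dimethylnonan-1-ol | OCCC[C@@H](C)CCC[C@@H](C)CO[Si](C)(C)C(C)(C)C | intermediate
20 | tert-butyl{[(2R,6S)-9-iodo-2,6-dimethylnonyl]oxy}dimethylsilane | ICCC[C@@H](C)CCC[C@@H](C)CO[Si](C)(C)C(C)(C)C | intermediate
21 | tert-butyl{[(2R,6S)-2,6-dimethylundec-10-yn-1-yl]oxy}dimethylsilane | C#CCCC[C@@H](C)CCC[C@@H](C)CO[Si](C)(C)C(C)(C)C | intermediate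
22 | {(1E,6S,10R)-11-[(tert-butyldimethylsilyl)oxy]-2,6,10-trimethylundec-1-en-1-yl}dimethylalumane (not isolated) | C[Al](C)/C=C(\C)CCC[C@@H](C)CCC[C@@H](C)CO[Si](C)(C)C(C)(C)C | intermediate
23 | tert-butyl{[(2R,6S,10E)-12-(1,4-dimethoxy-3-methylnaphthalen-2-yl)-2,6,10-trimethyldodec-10-en-1-yl]oxy}dimethylsilane | COc1c(C)c(C/C=C(\C)CCC[C@@H](C)CCC[C@@H](C)CO[Si](C)(C)C(C)(C)C)c(OC)c2ccccc12 | intermediate
24 | (2R,6S,10E)-12-(1,4-dimethoxy-3-methylnaphthalen-2-yl)-2,6,10-trimethyldodec-10-en-1-ol | COc1c(C)c(C/C=C(\C)CCC[C@@H](C)CCC[C@@H](C)CO)c(OC)c2ccccc12 | intermediate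
25 | 2-[(2E,7S,11R)-12-bromo-3,7,11-trimethyldodec-2-en-1-yl]-1,4-dimethoxy-3-methylnaphthalene | COc1c(C)c(C/C=C(\C)CCC[C@@H](C)CCC[C@@H](C)CBr)c(OC)c2ccccc12 | intermediate
26 | [(2R,6S,10E)-12-(1,4-dimethoxy-3-methylnaphthalen-2-yl)-2,6,10-trimethyldodec-10-en-1-yl]magnesium bromide (not isolated) | COc1c(C)c(C/C=C(\C)CCC[C@@H](C)CCC[C@@H](C)C[Mg]Br)c(OC)c2ccccc12 | intermediate
27 | 2-[(2E,7S,11R,14E,18E)-3,7,11,15,19-pentamethylhenicosa-2,14,18,20-tetraen-1-yl]-1,4-dimethoxy-3-methylnaphthalene | COc1c(C)c(C/C=C(\C)CCC[C@@H](C)CCC[C@@H](C)CC/C=C(\C)CC/C=C(\C)C=C)c(OC)c2ccccc12 | intermediate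
28 | 9-[(3E,7E,11R,15S,19E)-21-(1,4-dimethoxy-3-methylnaphthalen-2-yl)-3,7,11,15,19-pentamethylhenicosa-3,7,19-trien-1-yl]-9-borabicyclo[3.3.1]nonane (not isolated) | COc1c(C)c(C/C=C(\C)CCC[C@@H](C)CCC[C@@H](C)CC/C=C(\C)CC/C=C(\C)CCB3C4CCCC3CCC4)c(OC)c2ccccc12 | intermediate
29 | 2-[(2E,7S,11R,14E,18E,22E,27S)-3,7,11,15,19,23,27,31-octamethyldotriaconta-2,14,18,22-tetraen-1-yl]-1,4-dimethoxy-3-methylnaphthalene | COc1c(C)c(C/C=C(\C)CCC[C@@H](C)CCC[C@@H](C)CC/C=C(\C)CC/C=C(\C)CC/C=C(\C)CCC[C@@H](C)CCCC(C)C)c(OC)c2ccccc12 | intermediate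
30 | 2-methyl-3-[(2E,7S,11R,14E,18E,22E,27S)-3,7,11,15,19,23,27,31-octamethyldotriaconta-2,14,18,22-tetraen-1-yl]naphthalene-1,4-dione | CC1=C(C/C=C(\C)CCC[C@@H](C)CCC[C@@H](C)CC/C=C(\C)CC/C=C(\C)CC/C=C(\C)CCC[C@@H](C)CCCC(C)C)C(=O)c2ccccc2C1=O | target

**Step count and risks**

Total step count: 19. Longest linear sequence: 11 steps (steps 9 to 19, from 13).

Steps most likely to fail:

1. Step 18. What may go wrong is incomplete site or regiocontrol in the hydroboration (boron delivered to C20', or a second hydroboration), or slow alkyl transfer from boron to palladium with protodeboronation or β-hydride loss. The fallback sets out from 27 and 6 and comes back at 29. Tetraene 27 is hydroborated with 9-BBN as before to borane 28, which is oxidised (NaOH, H2O2) to the primary alcohol (3E,7E,11R,15S,19E)-21-(1,4-dimethoxy-3-methylnaphthalen-2-yl)-3,7,11,15,19-pentamethylhenicosa-3,7,19-trien-1-ol F1; this can be freed from regioisomers by chromatography. Appel-type iodination (I2, PPh3, imidazole) gives the homoallylic iodide 2-[(2E,7S,11R,14E,18E)-21-iodo-3,7,11,15,19-pentamethylhenicosa-2,14,18-trien-1-yl]-1,4-dimethoxy-3-methylnaphthalene F2. Zinc insertion (Zn dust, LiCl, THF) gives the alkylzinc iodide F3, which is joined to 6 by Negishi coupling (Pd(dppf)Cl2, THF) to give 29.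

2. Step 17. What may go wrong is attack of the copper-bound alkyl group at the γ-terminus (C15') with allylic transposition, erosion of the C14'=C15' geometry, or acyl attack of the Grignard reagent on the acetate. The fallback sets out from 12 and 25 and comes back at 27. Acetate 12 is converted by Tsuji–Trost sulfonylation (sodium 4-methylbenzenesulfinate, Pd(PPh3)4) into the allylic sulfone 1-methyl-4-{[(2E,6E)-3,7-dimethylnona-2,6,8-trien-1-yl]sulfonyl}benzene F4. F4 is deprotonated (n-BuLi, THF/DMPU, −78 °C) and alkylated at the sulfonyl-bearing carbon by bromide 25, giving the C13'-sulfonyl derivative of 27, 2-[(2E,7S,11R,14E,18E)-3,7,11,15,19-pentamethyl-13-(4-methylbenzenesulfonyl)henicosa-2,14,18,20-tetraen-1-yl]-1,4-dimethoxy-3-methylnaphthalene F5 (both C13' epimers). Reductive desulfonylation (LiBHEt3, Pd(dppf)Cl2 cat., THF, 0 °C) gives 27.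

3. Step 14. What may go wrong is transfer of methyl instead of alkenyl from aluminium to the benzylic nickel species, homocoupling of the benzylic chloride, or carry-through of the minor regioisomer of methylalumination. The fallback sets out from 21 and 8 and comes back at 23, with the polarity of the coupling reversed. Alkyne 21 is methylaluminated as before to alane 22 and quenched with I2 to the alkenyl iodide tert-butyl{[(2R,6S,10E)-11-iodo-2,6,10-trimethylundec-10-en-1-yl]oxy}dimethylsilane F6, which can be purified. Chloride 8 is converted by zinc insertion (Zn dust, LiCl, THF) into [(1,4-dimethoxy-3-methylnaphthalen-2-yl)methyl]zinc chloride F7, and Negishi coupling of F6 with F7 (Pd(PPh3)4, THF) gives 23.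

**Further compounds**

F1 | step 18 | (3E,7E,11R,15S,19E)-21-(1,4-dimethoxy-3-methylnaphthalen-2-yl)-3,7,11,15,19-pentamethylhenicosa-3,7,19-trien-1-ol | COc1c(C)c(C/C=C(\C)CCC[C@@H](C)CCC[C@@H](C)CC/C=C(\C)CC/C=C(\C)CCO)c(OC)c2ccccc12
F2 | step 18 | 2-[(2E,7S,11R,14E,18E)-21-iodo-3,7,11,15,19-pentamethylhenicosa-2,14,18-trien-1-yl]-1,4-dimethoxy-3-methylnaphthalene | COc1c(C)c(C/C=C(\C)CCC[C@@H](C)CCC[C@@H](C)CC/C=C(\C)CC/C=C(\C)CCI)c(OC)c2ccccc12
F3 | step 18 | [(3E,7E,11R,15S,19E)-21-(1,4-dimethoxy-3-methylnaphthalen-2-yl)-3,7,11,15,19-pentamethylhenicosa-3,7,19-trien-1-yl]zinc iodide | COc1c(C)c(C/C=C(\C)CCC[C@@H](C)CCC[C@@H](C)CC/C=C(\C)CC/C=C(\C)CC[Zn]I)c(OC)c2ccccc12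
F4 | step 17 | 1-methyl-4-{[(2E,6E)-3,7-dimethylnona-2,6,8-trien-1-yl]sulfonyl}benzene | Cc1ccc(cc1)S(=O)(=O)C/C=C(\C)CC/C=C(\C)C=C
F5 | step 17 | 2-[(2E,7S,11R,14E,18E)-3,7,11,15,19-pentamethyl-13-(4-methylbenzenesulfonyl)henicosa-2,14,18,20-tetraen-1-yl]-1,4-dimethoxy-3-methylnaphthalene (both C13' epimers) | COc1c(C)c(C/C=C(\C)CCC[C@@H](C)CCC[C@@H](C)CC(/C=C(\C)CC/C=C(\C)C=C)S(=O)(=O)c3ccc(C)cc3)c(OC)c2ccccc12
F6 | step 14 | tert-butyl{[(2R,6S,10E)-11-iodo-2,6,10-trimethylundec-10-en-1-yl]oxy}dimethylsilane | I/C=C(\C)CCC[C@@H](C)CCC[C@@H](C)CO[Si](C)(C)C(C)(C)C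
F7 | step 14 | [(1,4-dimethoxy-3-methylnaphthalen-2-yl)methyl]zinc chloride | COc1c(C)c(C[Zn]Cl)c(OC)c2ccccc12
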